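**Plan**

1. Retrosynthesis: cut the bridging CH–aryl bond at C6 of the 2‑methylbutanoyl chroman (o‑quinone methide of the isobutyryl half + free 2‑methylbutanoyl chroman), then the CH–alkyl bond (aryl aldehyde + Grignard reagent), then both C8 aryl–acyl bonds, then the pyran C2–C3 bond.
2. Enabling feature: in each 2,2‑dimethylchroman ring, C2 is an O‑bound CMe2 carbon, i.e. the carbon of an aryl isopropyl ether, and its methine hydrogen lies 1,5 to benzylic C4. A 1,5‑hydride shift from O–CH(CH3)2 to C4 of an arylidene Meldrum's acid makes C2 an oxocarbenium carbon and C3 an enolate carbon, which then join.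
3. Forward: symmetric 2,4,6‑triisopropoxybenzaldehyde → arylidene Meldrum's acid → pyran ring by internal redox (one batch serves both halves; the protecting group becomes C2 and its two methyls) → removal of the C3 helper → C8 acylation with the two acids → de‑isopropylation → formylation and Grignard addition on the isobutyryl half → union of the halves.
4. Stereochemistry: the side‑chain centre is bought as (R)‑2‑methylbutanoic acid and carried only through acidic, low‑temperature steps. The bridge centre is set in the last step by a chiral phosphoric acid acting on a planar o‑quinone methide, onto which both carbinol epimers converge.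

Key step: step 3

Assumption 1: 2,4,6‑trihydroxybenzaldehyde, Meldrum's acid, (R)‑2‑methylbutanoic acid and 1‑bromo‑5‑methylhexane are taken as purchasable.
Assumption 2: the facial sense of the phosphoric acid step cannot be predicted with certainty for this pair of partners; the route is written with (R)‑TRIP, and the (S)‑catalyst would be used if the sense proves opposite.

**Route**

Step 1
Reactants: 1 2,4,6‑trihydroxybenzaldehyde; 2 2‑bromopropane
Product: 3 2,4,6‑triisopropoxybenzaldehyde
Conditions: 2 (6 equiv), K2CO3 (4.5 equiv), DMF, 70 °C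
Reagents that add atoms: 2‑bromopropane (2), CC(C)Br
Why: Williamson ether synthesis; carbonate in DMF with excess secondary bromide should alkylate all three phenols, the formyl group disfavouring C‑alkylation of the phloroglucinol nucleus.

Step 2
Reactants: 3 2,4,6‑triisopropoxybenzaldehyde; 4 Meldrum's acid (2,2‑dimethyl‑1,3‑dioxane‑4,6‑dione)
Product: 5 2,2‑dimethyl‑5‑[(2,4,6‑triisopropoxyphenyl)methylidene]‑1,3‑dioxane‑4,6‑dione
Conditions: pyrrolidine (10 mol%), AcOH (10 mol%), toluene, 4 Å MS, rt → 45 °C
Reagents that add atoms: Meldrum's acid (4), CC1(C)OC(=O)CC(=O)O1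
Why: Knoevenagel condensation; the acidic Meldrum's acid condenses with the aryl aldehyde under iminium catalysis while the sieves remove water.

Step 3
Reactants: 5 2,2‑dimethyl‑5‑[(2,4,6‑triisopropoxyphenyl)methylidene]‑1,3‑dioxane‑4,6‑dione
Product: 7 5,7‑diisopropoxy‑2,2,2',2'‑tetramethylspiro[chromane‑3,5'‑[1,3]dioxane]‑4',6'‑dione, via oxocarbenium enolate zwitterion 6 (not isolated)
Conditions: Sc(OTf)3 (10 mol%), ClCH2CH2Cl, 80 °C
Reagents that add atoms: none
Why: Sc(III) chelates the two Meldrum's acid carbonyls of 5 and raises the electrophilicity of the benzylidene carbon, which lies 1,5 to the methine hydrogen of either ortho isopropyl ether; hydride transfer through a six‑membered transition state gives zwitterion 6 (ArO+=CMe2 next to a Meldrum's acid enolate), whose enolate carbon collapses onto the cationic carbon to form the C2–C3 bond. The closest known reaction type is the Lewis‑acid‑catalysed internal redox cyclization (1,5‑hydride shift/ring closure, the ether counterpart of the tert‑amino effect) of ortho‑alkoxybenzylidene 1,3‑dicarbonyl compounds to 3,4‑dihydro‑2H‑chromenes. The pyran ring closes in a 6‑endo‑trig mode with respect to the C=O+ bond (enolexo with respect to the nucleophile), and no other ring size is possible because donor and acceptor carbons are fixed 1,5 to each other. No stereocentre is formed, since C2 carries two methyls and C3 is the spiro carbon of a symmetric dioxanedione. The step needs hydride transfer to win over retro‑Knoevenagel cleavage and ether loss, and it needs a single constitutional product. The mirror symmetry of the triether makes the two ortho donors equivalent, the para isopropoxy group cannot reach the acceptor, the tertiary α‑oxy C–H is the best hydride donor present, and the two ortho substituents twist the arylidene out of conjugation with the electron‑rich ring so that the acceptor stays electrophilic.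

Step 4
Reactants: 7 5,7‑diisopropoxy‑2,2,2',2'‑tetramethylspiro[chromane‑3,5'‑[1,3]dioxane]‑4',6'‑dione
Product: 8 rac‑5,7‑diisopropoxy‑2,2‑dimethylchromane‑3‑carboxylic acid
Conditions: pyridine/H2O (9:1), 100 °C; then dilute HCl work‑up
Reagents that add atoms: water, O
Why: hydrolysis of the 5,5‑disubstituted Meldrum's acid gives the malonic acid with loss of acetone, and this decarboxylates on heating (standard Meldrum's acid hydrolysis/decarboxylation); the C3 centre formed here is racemic and is erased in step 5.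

Step 5
Reactants: 8 rac‑5,7‑diisopropoxy‑2,2‑dimethylchromane‑3‑carboxylic acid
Product: 10 5,7‑diisopropoxy‑2,2‑dimethylchromane, via Barton ester 9 (not isolated)
Conditions: 1‑hydroxypyridine‑2(1H)‑thione, DCC, DMAP (cat.), CH2Cl2, 0 °C → rt, dark; then t‑BuSH (10 equiv), hν (tungsten lamp), rt
Reagents that add atoms: none
Why: Barton reductive decarboxylation; the secondary C3 radical is capped by hydrogen transfer from the thiol, used in large excess so that this outruns β‑scission of the C2–O1 bond.

Step 6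
Reactants: 10 5,7‑diisopropoxy‑2,2‑dimethylchromane; 11 (R)‑2‑methylbutanoic acid
Product: 13 (2R)‑1‑(5,7‑diisopropoxy‑2,2‑dimethylchroman‑8‑yl)‑2‑methylbutan‑1‑one, via acyl trifluoroacetate 12 (not isolated)
Conditions: TFAA (2.5 equiv), 85% H3PO4 (cat.), CH2Cl2, 0 °C → rt
Reagents that add atoms: (R)‑2‑methylbutanoic acid (11), CC[C@@H](C)C(=O)O
Why: Friedel–Crafts acylation by the mixed‑anhydride method; C8, between the tied‑back ring oxygen and O7, is the accessible nucleophilic position (as in 5,7‑di‑O‑alkylflavans), whereas C6 sits between two isopropoxy groups, and the base‑free conditions should leave the α‑stereocentre brought in with 11 untouched.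

Step 7
Reactants: 13 (2R)‑1‑(5,7‑diisopropoxy‑2,2‑dimethylchroman‑8‑yl)‑2‑methylbutan‑1‑one
Product: 14 (2R)‑1‑(5,7‑dihydroxy‑2,2‑dimethylchroman‑8‑yl)‑2‑methylbutan‑1‑one
Conditions: BCl3 (1 M in CH2Cl2, 4 equiv), CH2Cl2, −78 → 0 °C; then ice‑water
Reagents that add atoms: none
Why: BCl3 cleavage of aryl isopropyl ethers; the ketone‑chelated C7 ether should go at −78 °C and the C5 ether on warming to 0 °C, the low temperature limiting enolisation of the ketone and heterolysis of the pyran C2–O1 bond.

Step 8
Reactants: 10 5,7‑diisopropoxy‑2,2‑dimethylchromane; 15 2‑methylpropanoic acid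
Product: 17 1‑(5,7‑diisopropoxy‑2,2‑dimethylchroman‑8‑yl)‑2‑methylpropan‑1‑one, via acyl trifluoroacetate 16 (not isolated)
Conditions: TFAA (2.5 equiv), 85% H3PO4 (cat.), CH2Cl2, 0 °C → rt
Reagents that add atoms: 2‑methylpropanoic acid (15), CC(C)C(=O)O
Why: the same mixed‑anhydride Friedel–Crafts acylation as in step 6, with the same steric preference for C8.

Step 9
Reactants: 17 1‑(5,7‑diisopropoxy‑2,2‑dimethylchroman‑8‑yl)‑2‑methylpropan‑1‑one
Product: 18 1‑(5,7‑dihydroxy‑2,2‑dimethylchroman‑8‑yl)‑2‑methylpropan‑1‑one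
Conditions: BCl3 (1 M in CH2Cl2, 4 equiv), CH2Cl2, −78 → 0 °C; then ice‑water
Reagents that add atoms: none
Why: BCl3 cleavage of the two aryl isopropyl ethers as in step 7.

Step 10
Reactants: 18 1‑(5,7‑dihydroxy‑2,2‑dimethylchroman‑8‑yl)‑2‑methylpropan‑1‑one
Product: 19 5,7‑dihydroxy‑2,2‑dimethyl‑8‑(2‑methylpropanoyl)chromane‑6‑carbaldehyde
Conditions: POCl3 (1.5 equiv), DMF (3 equiv), EtOAc, 0 °C → rt; then H2O, 50 °C
Reagents that add atoms: N,N‑dimethylformamide, CN(C)C=O; water, O
Why: Vilsmeier–Haack formylation; C6 is the only free ring position and is activated by two ortho hydroxyls and the para ring oxygen, as in the usual formylation of acylphloroglucinols.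

Step 11
Reactants: 19 5,7‑dihydroxy‑2,2‑dimethyl‑8‑(2‑methylpropanoyl)chromane‑6‑carbaldehyde; 20 1‑bromo‑5‑methylhexane
Product: 22 rac‑1‑[5,7‑dihydroxy‑6‑(1‑hydroxy‑6‑methylheptyl)‑2,2‑dimethylchroman‑8‑yl]‑2‑methylpropan‑1‑one, via 5‑methylhexylmagnesium bromide 21 (not isolated)
Conditions: 20 (3.5 equiv), Mg, THF, rt → 40 °C; then 19, THF, −40 → 0 °C; then pH 7 buffer; crude product used at once
Reagents that add atoms: 1‑bromo‑5‑methylhexane (20), CC(C)CCCCBr
Why: Grignard addition to the aldehyde; two equivalents form the bis‑phenoxide, which shields the hindered phenoxide‑conjugated ketone, and the next adds to the magnesium‑chelated formyl group, the carbinol centre being formed unselectively on purpose because step 12 erases it.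

Step 12
Reactants: 22 rac‑1‑[5,7‑dihydroxy‑6‑(1‑hydroxy‑6‑methylheptyl)‑2,2‑dimethylchroman‑8‑yl]‑2‑methylpropan‑1‑one; 14 (2R)‑1‑(5,7‑dihydroxy‑2,2‑dimethylchroman‑8‑yl)‑2‑methylbutan‑1‑one
Product: 24 1‑[6‑[(1R)‑1‑[5,7‑dihydroxy‑2,2‑dimethyl‑8‑[(2R)‑2‑methylbutanoyl]chroman‑6‑yl]‑6‑methylheptyl]‑5,7‑dihydroxy‑2,2‑dimethylchroman‑8‑yl]‑2‑methylpropan‑1‑one, via o‑quinone methide 23 (not isolated)
Conditions: (R)‑TRIP (10 mol%), 5 Å MS, toluene, −20 °C; Et3N quench
Reagents that add atoms: none
Why: chiral phosphoric acid catalysed enantioselective Friedel–Crafts addition to an o‑quinone methide made in situ: the acid dehydrates either epimer of 22 to planar 23 (stereoconvergent), binds its carbonyl oxygen and a phenol OH of 14, and should direct C6 of 14 to one face of the exocyclic C=C, so that the bridge configuration follows from which ring is electrophile and which is nucleophile and not from the remote acyl groups, while the side‑chain centre of 14 is not touched.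

**Compound list**

1 | 2,4,6‑trihydroxybenzaldehyde | O=Cc1c(O)cc(O)cc1O | starting material
2 | 2‑bromopropane | CC(C)Br | starting material
3 | 2,4,6‑triisopropoxybenzaldehyde | CC(C)Oc1cc(OC(C)C)c(C=O)c(OC(C)C)c1 | intermediate
4 | Meldrum's acid | CC1(C)OC(=O)CC(=O)O1 | starting material
5 | 2,2‑dimethyl‑5‑[(2,4,6‑triisopropoxyphenyl)methylidene]‑1,3‑dioxane‑4,6‑dione | CC(C)Oc1cc(OC(C)C)c(C=C2C(=O)OC(C)(C)OC2=O)c(OC(C)C)c1 | intermediate
6 | aryl oxocarbenium / Meldrum's acid enolate zwitterion | CC(C)Oc1cc(OC(C)C)c(CC2=C([O-])OC(C)(C)OC2=O)c([O+]=C(C)C)c1 | intermediate (not isolated)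
7 | 5,7‑diisopropoxy‑2,2,2',2'‑tetramethylspiro[chromane‑3,5'‑[1,3]dioxane]‑4',6'‑dione | CC(C)Oc1cc(OC(C)C)c2CC3(C(=O)OC(C)(C)OC3=O)C(C)(C)Oc2c1 | intermediate
8 | rac‑5,7‑diisopropoxy‑2,2‑dimethylchromane‑3‑carboxylic acid | CC(C)Oc1cc(OC(C)C)c2CC(C(=O)O)C(C)(C)Oc2c1 | intermediate
9 | Barton ester of 8 (2‑thioxopyridin‑1(2H)‑yl ester) | CC(C)Oc1cc(OC(C)C)c2CC(C(=O)On3ccccc3=S)C(C)(C)Oc2c1 | intermediate (not isolated)
10 | 5,7‑diisopropoxy‑2,2‑dimethylchromane | CC(C)Oc1cc(OC(C)C)c2CCC(C)(C)Oc2c1 | intermediate
11 | (R)‑2‑methylbutanoic acid | CC[C@@H](C)C(=O)O | starting material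
12 | (R)‑2‑methylbutanoic trifluoroacetic anhydride | CC[C@@H](C)C(=O)OC(=O)C(F)(F)F | intermediate (not isolated)
13 | (2R)‑1‑(5,7‑diisopropoxy‑2,2‑dimethylchroman‑8‑yl)‑2‑methylbutan‑1‑one | CC[C@@H](C)C(=O)c1c(OC(C)C)cc(OC(C)C)c2CCC(C)(C)Oc12 | intermediate
14 | (2R)‑1‑(5,7‑dihydroxy‑2,2‑dimethylchroman‑8‑yl)‑2‑methylbutan‑1‑one | CC[C@@H](C)C(=O)c1c(O)cc(O)c2CCC(C)(C)Oc12 | intermediate
15 | 2‑methylpropanoic acid | CC(C)C(=O)O | starting material
16 | 2‑methylpropanoic trifluoroacetic anhydride | CC(C)C(=O)OC(=O)C(F)(F)F | intermediate (not isolated)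
17 | 1‑(5,7‑diisopropoxy‑2,2‑dimethylchroman‑8‑yl)‑2‑methylpropan‑1‑one | CC(C)C(=O)c1c(OC(C)C)cc(OC(C)C)c2CCC(C)(C)Oc12 | intermediate
18 | 1‑(5,7‑dihydroxy‑2,2‑dimethylchroman‑8‑yl)‑2‑methylpropan‑1‑one | CC(C)C(=O)c1c(O)cc(O)c2CCC(C)(C)Oc12 | intermediate
19 | 5,7‑dihydroxy‑2,2‑dimethyl‑8‑(2‑methylpropanoyl)chromane‑6‑carbaldehyde | CC(C)C(=O)c1c(O)c(C=O)c(O)c2CCC(C)(C)Oc12 | intermediate
20 | 1‑bromo‑5‑methylhexane | CC(C)CCCCBr | starting material
21 | 5‑methylhexylmagnesium bromide | CC(C)CCCC[Mg]Br | intermediate (not isolated)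
22 | rac‑1‑[5,7‑dihydroxy‑6‑(1‑hydroxy‑6‑methylheptyl)‑2,2‑dimethylchroman‑8‑yl]‑2‑methylpropan‑1‑one | CC(C)CCCCC(O)c1c(O)c(C(=O)C(C)C)c2OC(C)(C)CCc2c1O | intermediate
23 | o‑quinone methide from 22 (6‑(6‑methylheptylidene), C5 carbonyl) | CC(C)CCCCC=C1C(=O)C2=C(OC(C)(C)CC2)C(C(=O)C(C)C)=C1O | intermediate (not isolated)
24 | 1‑[6‑[(1R)‑1‑[5,7‑dihydroxy‑2,2‑dimethyl‑8‑[(2R)‑2‑methylbutanoyl]chroman‑6‑yl]‑6‑methylheptyl]‑5,7‑dihydroxy‑2,2‑dimethylchroman‑8‑yl]‑2‑methylpropan‑1‑one | CC[C@@H](C)C(=O)c1c(O)c([C@H](CCCCC(C)C)c2c(O)c3c(c(C(=O)C(C)C)c2O)OC(C)(C)CC3)c(O)c2c1OC(C)(C)CC2 | target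

**Step count and risks**

Total steps: 12. Longest linear sequence: 10 (steps 1–5, 8–12).

Steps most likely to fail:

Step 12. Facial discrimination in the attack on the o‑quinone methide may be insufficient. Acid‑mediated reversible cleavage of the new aryl–CH bond may erode the bridge configuration or exchange the halves, and the o‑quinone methide may tautomerise to the alkenylphenol. The fallback sets out from 22 and 14 and returns at 24. The coupling is run with an achiral acid (diphenyl phosphate, 5 mol%, CH2Cl2, 0 °C), which should give 24 together with its bridge epimer, 1‑[6‑[(1S)‑1‑[5,7‑dihydroxy‑2,2‑dimethyl‑8‑[(2R)‑2‑methylbutanoyl]chroman‑6‑yl]‑6‑methylheptyl]‑5,7‑dihydroxy‑2,2‑dimethylchroman‑8‑yl]‑2‑methylpropan‑1‑one F1. The two are diastereomers because the side‑chain centre is fixed, and they are separated by preparative HPLC on a polysaccharide chiral stationary phase.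

Step 3. Hydride transfer may be too slow because the trialkoxyaryl ring lowers the electrophilicity of the benzylidene carbon, so that the Lewis acid causes retro‑Knoevenagel cleavage or loss of an isopropyl group instead. The fallback sets out from 3 and returns at 10, building the pyran ring by a cycloaddition. BCl3 (1 equiv, CH2Cl2, −78 °C) removes one formyl‑chelated ortho isopropyl group to give 2‑hydroxy‑4,6‑diisopropoxybenzaldehyde F2. NaBH4 in MeOH reduces this to 2‑(hydroxymethyl)‑3,5‑diisopropoxyphenol F3. Heating F3 with excess isobutene in a sealed tube (toluene, about 160 °C) generates the parent o‑quinone methide, which undergoes inverse‑demand hetero‑Diels–Alder addition with the substituted alkene carbon bonding to oxygen, giving 10.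

Step 7. Boron chelation between the ketone and the pyran oxygen may trigger heterolysis of the C2–O1 bond (ring opening), and acid‑promoted enolisation may erode the side‑chain configuration. The fallback sets out from 10 and 11 and returns at 14, with the order of events reversed. Compound 10 is de‑isopropylated with BCl3 before any carbonyl is present, giving 5,7‑dihydroxy‑2,2‑dimethylchromane F4. Any ring‑opened material has two equivalent hydroxyls flanking the side chain and should reclose to the same chromane on brief treatment with Amberlyst‑15. Acid 11 is converted with oxalyl chloride and catalytic DMF into (R)‑2‑methylbutanoyl chloride F5. F4 is acylated with F5 and AlCl3 in CH2Cl2/PhNO2 at 0 °C (classical Friedel–Crafts acylation of phloroglucinol‑type phenols). Compound 14 is then separated by chromatography from the regioisomer (2R)‑1‑(5,7‑dihydroxy‑2,2‑dimethylchroman‑6‑yl)‑2‑methylbutan‑1‑one F6, which has a different hydrogen‑bonding pattern.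

Further compounds
F1 | step 12 | 1‑[6‑[(1S)‑1‑[5,7‑dihydroxy‑2,2‑dimethyl‑8‑[(2R)‑2‑methylbutanoyl]chroman‑6‑yl]‑6‑methylheptyl]‑5,7‑dihydroxy‑2,2‑dimethylchroman‑8‑yl]‑2‑methylpropan‑1‑one | CC[C@@H](C)C(=O)c1c(O)c([C@@H](CCCCC(C)C)c2c(O)c3c(c(C(=O)C(C)C)c2O)OC(C)(C)CC3)c(O)c2c1OC(C)(C)CC2
F2 | step 3 | 2‑hydroxy‑4,6‑diisopropoxybenzaldehyde | CC(C)Oc1cc(O)c(C=O)c(OC(C)C)c1
F3 | step 3 | 2‑(hydroxymethyl)‑3,5‑diisopropoxyphenol | CC(C)Oc1cc(O)c(CO)c(OC(C)C)c1
F4 | step 7 | 5,7‑dihydroxy‑2,2‑dimethylchromane | Oc1cc(O)c2CCC(C)(C)Oc2c1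
F5 | step 7 | (R)‑2‑methylbutanoyl chloride | CC[C@@H](C)C(=O)Cl
F6 | step 7 | (2R)‑1‑(5,7‑dihydroxy‑2,2‑dimethylchroman‑6‑yl)‑2‑methylbutan‑1‑one | CC[C@@H](C)C(=O)c1c(O)cc2OC(C)(C)CCc2c1O
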